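## Retrosynthetic overview

- The enone arm (ring E–CO–CH=CH–) is disconnected last from ring D by a Mizoroki–Heck reaction of an aryl bromide; all phenols travel as MOM ethers.
- Enabling feature: C3 of ring C is alpha to the C4 ketone and is bonded to ring D ortho to the ring-D hydroxyl. With one extra carboxyl carbon on C3, the array O–C(ring D)=C(ring D)–C3–C(=O) is a benzofuran-2(3H)-one, so the core is the decarboxylation product of a spiro[benzofuran-3,3'-chroman]-2,4'-dione whose lactone is a temporary ring.
- Key disconnection: the spiro diketone is cut at O1–C2 and C3–C4 into a salicyloyl pyrazole (ring A) and a 3-benzylidenebenzofuranone (rings B and D). Forward, an enantioselective oxa-Michael addition is followed by closure of ring C through C-acylation of the lactone enolate (C3–C4).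
- Ring order: temporary lactone (preformed), then ring C (key step; C2 is set and locked by the quaternary C3), then lactone opening with loss of its carbonyl as CO2 in the last step, where C3–H is set trans to C2 under thermodynamic control.

Key step: step 8

Assumption: the route is written for the squaramide pseudoenantiomer that delivers the required (2'S) series of the spiro diketone.

Remark: the configuration drawn at the spiro carbon is the one expected from the model given in the key step; it is erased in the last step and does not affect the outcome.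

## Route

Step 1
Reactants: 1 2-hydroxyphenylacetic acid
Product: 2 2-(5-bromo-2-hydroxyphenyl)acetic acid
Conditions: NBS (1.0 equiv), MeCN, 0 °C to rt
Reagents that add atoms: N-bromosuccinimide, O=C1CCC(=O)N1Br
Why: Electrophilic aromatic bromination, directed by the phenolic hydroxyl to its para position, the free ortho position being the more hindered one.

Step 2
Reactants: 2 2-(5-bromo-2-hydroxyphenyl)acetic acid
Product: 3 5-bromobenzofuran-2(3H)-one
Conditions: TsOH·H2O (5 mol %), toluene, reflux, Dean–Stark trap
Reagents that add atoms: none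
Why: Acid-catalysed intramolecular Fischer esterification should close the five-membered aryl lactone with azeotropic removal of water.

Step 3
Reactants: 4 4-hydroxybenzaldehyde
Product: 5 4-(methoxymethoxy)benzaldehyde
Conditions: MOMCl, i-Pr2NEt, CH2Cl2, 0 °C to rt
Reagents that add atoms: chloromethyl methyl ether (MOMCl), COCCl
Why: Williamson-type O-alkylation of the phenol gives the MOM ether, which later tolerates amine bases, Grignard-free palladium chemistry and hydroxide.

Step 4
Reactants: 3 5-bromobenzofuran-2(3H)-one; 5 4-(methoxymethoxy)benzaldehyde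
Product: 6 (E)-5-bromo-3-[4-(methoxymethoxy)benzylidene]benzofuran-2(3H)-one
Conditions: piperidinium acetate (10 mol %), toluene, 4 Å molecular sieves, 60 °C
Reagents that add atoms: none
Why: Knoevenagel condensation at the acidic C3 methylene of the lactone should give mainly the E isomer (aryl anti to the lactone carbonyl), and the geometry is of no consequence because the next use of this alkene begins with a reversible conjugate addition.

Step 5
Reactants: 7 2,4,6-trihydroxybenzaldehyde
Product: 8 2-hydroxy-4,6-bis(methoxymethoxy)benzaldehyde
Conditions: MOMCl (2.2 equiv), i-Pr2NEt (2.5 equiv), CH2Cl2, 0 °C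
Reagents that add atoms: chloromethyl methyl ether (MOMCl), COCCl
Why: Williamson-type MOM ether formation alkylates the 4-hydroxyl and one of the two equivalent ortho hydroxyls, while the second ortho hydroxyl stays free because of its hydrogen bond to the formyl group and the limited amount of reagent.

Step 6
Reactants: 8 2-hydroxy-4,6-bis(methoxymethoxy)benzaldehyde
Product: 9 2-hydroxy-4,6-bis(methoxymethoxy)benzoic acid
Conditions: NaClO2, NaH2PO4, 2-methyl-2-butene (excess), t-BuOH/H2O, 0 °C to rt
Reagents that add atoms: sodium chlorite (NaClO2), [Na+].[O-]Cl=O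
Why: Pinnick oxidation converts the aldehyde to the acid under buffered conditions that leave the MOM acetals and the chelated phenol intact, 2-methyl-2-butene removing the hypochlorite that would chlorinate the electron-rich ring.

Step 7
Reactants: 9 2-hydroxy-4,6-bis(methoxymethoxy)benzoic acid
Product: 10 [2-hydroxy-4,6-bis(methoxymethoxy)phenyl](1H-pyrazol-1-yl)methanone
Conditions: 1H-pyrazole, DCC, DMAP (10 mol %), CH2Cl2, 0 °C to rt
Reagents that add atoms: 1H-pyrazole, c1cn[nH]c1
Why: Steglich-type carbodiimide coupling relays the O-acylisourea through DMAP to the pyrazole N–H, the chelated ortho phenol being too weak a nucleophile to compete, and gives an activated amide whose leaving group is neutral and non-basic.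

Step 8
Reactants: 10 [2-hydroxy-4,6-bis(methoxymethoxy)phenyl](1H-pyrazol-1-yl)methanone; 6 (E)-5-bromo-3-[4-(methoxymethoxy)benzylidene]benzofuran-2(3H)-one
Product: 12 (2'S,3R)-5-bromo-5',7'-bis(methoxymethoxy)-2'-[4-(methoxymethoxy)phenyl]spiro[benzofuran-3(2H),3'-chroman]-2,4'-dione, via oxa-Michael enolate 11 (not isolated)
Conditions: bifunctional squaramide from 9-amino-9-deoxy-epi-quinidine or -epi-quinine and 3,5-bis(trifluoromethyl)aniline (10 mol %; whichever series gives the 2'S product), 6 (1.1 equiv), CH2Cl2, 4 Å molecular sieves, rt
Reagents that add atoms: none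
Why: Proposed new method: the quinuclidine nitrogen of the catalyst deprotonates the chelated phenol of 10 while the squaramide N–H pair binds the lactone carbonyl of 6, the phenoxide adds to the Si face of the benzylidene carbon (O1–C2 bond) to give the ion-paired lactone enolate 11, and the enolate carbon then attacks the neighbouring N-acylpyrazole carbonyl and expels neutral pyrazole, which forms the C3–C4 bond. The closest known reaction types are the tandem oxa-Michael/Dieckmann annulation of salicylate esters with acrylates, the squaramide-catalysed oxa-Michael-initiated spiroannulations of 3-ylidene oxindoles and benzofuranones, and the C-acylation of 3-substituted benzofuranone enolates by O-to-C acyl transfer. Ring C is closed by a 6-exo-trig acyl substitution at the enolate carbon, the alternative O-acylation requiring an eight-membered ring. The C2' centre is set by the catalyst-controlled face of the conjugate addition and is locked at once, because the quaternary spiro carbon leaves no enolisable hydrogen and therefore no retro-oxa-Michael pathway; the spiro centre is substrate-controlled (the C2'–H bond lies in the enolate plane toward the benzo ring to minimise allylic 1,3-strain and the acyl group arrives from the face that carries O1, which puts the 2'-aryl group cis to the lactone carbonyl) and is erased in step 13. The step needs ring closure to outrun both reversal of the oxa-Michael addition and any uncatalysed background reaction, which the activated amide with a non-basic leaving group, the out-of-plane twist of the doubly ortho-substituted aroyl group and the six-membered transition state are meant to secure.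

Step 9
Reactants: 13 2,4-dihydroxybenzaldehyde
Product: 14 2,4-bis(methoxymethoxy)benzaldehyde
Conditions: MOMCl (3 equiv), i-Pr2NEt (4 equiv), CH2Cl2, 0 °C to reflux
Reagents that add atoms: chloromethyl methyl ether (MOMCl), COCCl
Why: Double Williamson-type MOM ether formation, the excess of reagent and warming also alkylating the chelated ortho hydroxyl.

Step 10
Reactants: 14 2,4-bis(methoxymethoxy)benzaldehyde
Product: 15 1-[2,4-bis(methoxymethoxy)phenyl]prop-2-en-1-ol (racemic)
Conditions: vinylmagnesium bromide, THF, −78 to 0 °C; then H2O
Reagents that add atoms: vinylmagnesium bromide, C=C[Mg]Br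
Why: Grignard 1,2-addition to the aldehyde, assisted by chelation to the ortho MOM ether, gives a racemic carbinol whose stereocentre is removed in the next step.

Step 11
Reactants: 15 1-[2,4-bis(methoxymethoxy)phenyl]prop-2-en-1-ol
Product: 16 1-[2,4-bis(methoxymethoxy)phenyl]prop-2-en-1-one
Conditions: MnO2 (excess), CH2Cl2, rt
Reagents that add atoms: none
Why: Manganese dioxide oxidation of an allylic and benzylic alcohol gives the aryl vinyl ketone under neutral conditions that spare the MOM ethers, and the enone is used directly to limit polymerisation.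

Step 12
Reactants: 12 bromo spiro diketone; 16 1-[2,4-bis(methoxymethoxy)phenyl]prop-2-en-1-one
Product: 17 (2'S,3R)-5-{(E)-3-[2,4-bis(methoxymethoxy)phenyl]-3-oxoprop-1-en-1-yl}-5',7'-bis(methoxymethoxy)-2'-[4-(methoxymethoxy)phenyl]spiro[benzofuran-3(2H),3'-chroman]-2,4'-dione
Conditions: Pd(OAc)2 (5 mol %), P(o-tol)3 (12 mol %), Et3N (2 equiv), BHT (cat.), anhydrous MeCN, 80 °C
Reagents that add atoms: none
Why: Mizoroki–Heck reaction (oxidative addition of zerovalent palladium into the aryl C–Br bond, syn insertion of the enone, syn β-hydride elimination) should give the E-enone, and the quaternary spiro carbon makes the substrate insensitive to the amine base so that C2' is not at risk.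

Step 13
Reactants: 17 spiro diketone carrying the enone arm
Product: 20 (2R,3S)-3-{5-[(E)-3-(2,4-dihydroxyphenyl)-3-oxoprop-1-en-1-yl]-2-hydroxyphenyl}-5,7-dihydroxy-2-(4-hydroxyphenyl)chroman-4-one, via ring-opened beta-keto acid 18 (not isolated), via MOM-protected flavanone 19 (not isolated)
Conditions: LiOH (3 equiv), THF/H2O, 0 °C; then 3 M aq. HCl to pH 1, MeOH, 0 to 45 °C
Reagents that add atoms: none
Why: Hydroxide opens the activated aryl lactone at 0 °C (the C4 ketone is shielded and deactivated by the trioxygenated ring), acidification gives beta-keto acid 18, which loses CO2 through the usual cyclic transition state, the enol is protonated and equilibrated under acid to the trans-2,3-diequatorial ketone 19 (thermodynamic control at C3, with C2 untouched because no base is present once CO2 has left), and the same acidic methanol then cleaves the five MOM acetals.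

## Compound list

1 | 2-hydroxyphenylacetic acid | OC(=O)Cc1ccccc1O | starting material
2 | 2-(5-bromo-2-hydroxyphenyl)acetic acid | OC(=O)Cc1cc(Br)ccc1O | intermediate
3 | 5-bromobenzofuran-2(3H)-one | O=C1Cc2cc(Br)ccc2O1 | intermediate
4 | 4-hydroxybenzaldehyde | O=Cc1ccc(O)cc1 | starting material
5 | 4-(methoxymethoxy)benzaldehyde | COCOc1ccc(C=O)cc1 | intermediate
6 | (E)-5-bromo-3-[4-(methoxymethoxy)benzylidene]benzofuran-2(3H)-one | O=C1Oc2ccc(Br)cc2/C1=C\c1ccc(OCOC)cc1 | intermediate
7 | 2,4,6-trihydroxybenzaldehyde | O=Cc1c(O)cc(O)cc1O | starting material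
8 | 2-hydroxy-4,6-bis(methoxymethoxy)benzaldehyde | COCOc1cc(O)c(C=O)c(OCOC)c1 | intermediate
9 | 2-hydroxy-4,6-bis(methoxymethoxy)benzoic acid | COCOc1cc(O)c(C(=O)O)c(OCOC)c1 | intermediate
10 | [2-hydroxy-4,6-bis(methoxymethoxy)phenyl](1H-pyrazol-1-yl)methanone | COCOc1cc(O)c(C(=O)n2cccn2)c(OCOC)c1 | intermediate
11 | enolate of 5-bromo-3-{(S)-[3,5-bis(methoxymethoxy)-2-(1H-pyrazole-1-carbonyl)phenoxy][4-(methoxymethoxy)phenyl]methyl}benzofuran-2(3H)-one (ion-paired with the protonated catalyst) | COCOc1ccc([C@H](Oc2cc(OCOC)cc(OCOC)c2C(=O)n2cccn2)C2=C([O-])Oc3ccc(Br)cc23)cc1 | intermediate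
12 | (2'S,3R)-5-bromo-5',7'-bis(methoxymethoxy)-2'-[4-(methoxymethoxy)phenyl]spiro[benzofuran-3(2H),3'-chroman]-2,4'-dione (2'-aryl cis to the lactone carbonyl) | COCOc1ccc([C@@H]2Oc3cc(OCOC)cc(OCOC)c3C(=O)[C@]24C(=O)Oc3ccc(Br)cc34)cc1 | intermediate
13 | 2,4-dihydroxybenzaldehyde | O=Cc1ccc(O)cc1O | starting material
14 | 2,4-bis(methoxymethoxy)benzaldehyde | COCOc1ccc(C=O)c(OCOC)c1 | intermediate
15 | 1-[2,4-bis(methoxymethoxy)phenyl]prop-2-en-1-ol (racemic) | C=CC(O)c1ccc(OCOC)cc1OCOC | intermediate
16 | 1-[2,4-bis(methoxymethoxy)phenyl]prop-2-en-1-one | C=CC(=O)c1ccc(OCOC)cc1OCOC | intermediate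
17 | (2'S,3R)-5-{(E)-3-[2,4-bis(methoxymethoxy)phenyl]-3-oxoprop-1-en-1-yl}-5',7'-bis(methoxymethoxy)-2'-[4-(methoxymethoxy)phenyl]spiro[benzofuran-3(2H),3'-chroman]-2,4'-dione | COCOc1ccc([C@@H]2Oc3cc(OCOC)cc(OCOC)c3C(=O)[C@]24C(=O)Oc3ccc(/C=C/C(=O)c5ccc(OCOC)cc5OCOC)cc34)cc1 | intermediate
18 | (2S,3R)-3-{5-[(E)-3-[2,4-bis(methoxymethoxy)phenyl]-3-oxoprop-1-en-1-yl]-2-hydroxyphenyl}-5,7-bis(methoxymethoxy)-2-[4-(methoxymethoxy)phenyl]-4-oxochromane-3-carboxylic acid | O=C(/C=C/c1ccc(O)c([C@]2(C(=O)O)C(=O)c3c(OCOC)cc(OCOC)cc3O[C@H]2c2ccc(OCOC)cc2)c1)c1ccc(OCOC)cc1OCOC | intermediate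
19 | (2R,3S)-3-{5-[(E)-3-[2,4-bis(methoxymethoxy)phenyl]-3-oxoprop-1-en-1-yl]-2-hydroxyphenyl}-5,7-bis(methoxymethoxy)-2-[4-(methoxymethoxy)phenyl]chroman-4-one | O=C(/C=C/c1ccc(O)c([C@@H]2C(=O)c3c(OCOC)cc(OCOC)cc3O[C@H]2c2ccc(OCOC)cc2)c1)c1ccc(OCOC)cc1OCOC | intermediate
20 | (2R,3S)-3-{5-[(E)-3-(2,4-dihydroxyphenyl)-3-oxoprop-1-en-1-yl]-2-hydroxyphenyl}-5,7-dihydroxy-2-(4-hydroxyphenyl)chroman-4-one (CNP0272156.1) | O=C(/C=C/c1ccc(O)c([C@@H]2C(=O)c3c(O)cc(O)cc3O[C@H]2c2ccc(O)cc2)c1)c1ccc(O)cc1O | target

## Step count and risks

Total step count: 13.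
Longest linear sequence: 6 steps (steps 1, 2, 4, 8, 12, 13 from 1; equally steps 5, 6, 7, 8, 12, 13 from 7).

Steps most likely to fail:

1. Step 8. Ring closure at the hindered, electron-rich aroyl group may be slower than reversal of the oxa-Michael addition, so that no product accumulates, or the face selection by the catalyst may be incomplete. The fallback uses known chemistry at another oxidation level, sets out from 8 and 6, and returns at 12. Salicylaldehyde 8 (in place of 10) and 6 are combined under the same type of squaramide, using the pseudoenantiomer that gives the (2'S) product, in the oxa-Michael/aldol domino of salicylaldehydes, a known annulation whose sulfur counterpart is established for 3-ylidene oxindoles. The unhindered formyl group should capture the enolate far faster than the acylpyrazole and give the spiro-chromanol (2'S,3S,4'R)-5-bromo-4'-hydroxy-5',7'-bis(methoxymethoxy)-2'-[4-(methoxymethoxy)phenyl]spiro[benzofuran-3(2H),3'-chroman]-2-one F1 (carbinol configuration of no consequence). Dess–Martin periodinane added to the crude mixture then oxidises the benzylic alcohol to the ketone before the aldol step can revert, which gives 12.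

2. Step 13. During the basic opening the carboxylate may lose CO2 prematurely, and the enolate so formed can open ring C (retro-oxa-Michael), with loss of configurational integrity at C2; prolonged acid exposure may also equilibrate the hydroxychalcone arm with its flavanone. The fallback sets out from 17 and returns at 19. The lactone is opened under neutral conditions with allyl alcohol and catalytic DMAP in CH2Cl2 to the allyl ester prop-2-en-1-yl (2S,3R)-3-{5-[(E)-3-[2,4-bis(methoxymethoxy)phenyl]-3-oxoprop-1-en-1-yl]-2-hydroxyphenyl}-5,7-bis(methoxymethoxy)-2-[4-(methoxymethoxy)phenyl]-4-oxochromane-3-carboxylate F2. Pd(PPh3)4 and morpholine in THF at room temperature then remove the allyl group and CO2 (Tsuji–Trost deallylation with decarboxylation), the neighbouring ring-D phenol protonating the enolate, to give 19 as an isolated compound. Compound 19 is deprotected with HCl in methanol as in the last operation of step 13.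

3. Step 12. The aryl vinyl ketone may polymerise or be lost by conjugate addition at the temperature needed for oxidative addition, or the amine may open the activated lactone. The fallback sets out from 12 and 16 and returns at 17. Base-free Stille coupling of 12 with tributyl(vinyl)stannane (Pd(PPh3)4, toluene, 90 °C) gives the styrene (2'S,3R)-5-ethenyl-5',7'-bis(methoxymethoxy)-2'-[4-(methoxymethoxy)phenyl]spiro[benzofuran-3(2H),3'-chroman]-2,4'-dione F3. Cross-metathesis of F3 with 16 (second-generation Hoveyda–Grubbs catalyst, CH2Cl2, 40 °C) should then give 17 as the E-enone.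

Further compounds
F1 | step 8 | (2'S,3S,4'R)-5-bromo-4'-hydroxy-5',7'-bis(methoxymethoxy)-2'-[4-(methoxymethoxy)phenyl]spiro[benzofuran-3(2H),3'-chroman]-2-one | COCOc1ccc([C@@H]2Oc3cc(OCOC)cc(OCOC)c3[C@@H](O)[C@]24C(=O)Oc3ccc(Br)cc34)cc1
F2 | step 13 | prop-2-en-1-yl (2S,3R)-3-{5-[(E)-3-[2,4-bis(methoxymethoxy)phenyl]-3-oxoprop-1-en-1-yl]-2-hydroxyphenyl}-5,7-bis(methoxymethoxy)-2-[4-(methoxymethoxy)phenyl]-4-oxochromane-3-carboxylate | O=C(/C=C/c1ccc(O)c([C@]2(C(=O)OCC=C)C(=O)c3c(OCOC)cc(OCOC)cc3O[C@H]2c2ccc(OCOC)cc2)c1)c1ccc(OCOC)cc1OCOC
F3 | step 12 | (2'S,3R)-5-ethenyl-5',7'-bis(methoxymethoxy)-2'-[4-(methoxymethoxy)phenyl]spiro[benzofuran-3(2H),3'-chroman]-2,4'-dione | COCOc1ccc([C@@H]2Oc3cc(OCOC)cc(OCOC)c3C(=O)[C@]24C(=O)Oc3ccc(C=C)cc34)cc1
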